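What remained of the solid substrate after 10.0 h in the midnight run, 88.5% of its charge, opened the meeting.

| flask | solid substrate | reagent | remark | time |
|---|---|---|---|---|
| autumn | 0.41 M | 0.57 M | run made earlier |  |
| winter | 0.41 M | 0.90 M | run made earlier |  |
| midnight | 0.82 M | 0.41 M | run made earlier |  |
| flask | 0.41 M | 0.410 M |  | 10 h |

- autumn (time / h: solid substrate / %, first product / %): 0.833: 96.9, 0; 1.33: 96.3, 0; 2.00: 92.6, 1.3; 4.00: 88.7, 1.5; 6.00: 84.9, 4.0; 10.0: 75.6, 2.9
- winter (time / h: solid substrate / %, first product / %): 0.667: 99.9, 1.3; 2.00: 92.8, 0.2; 4.00: 88.1, 4.4; 5.00: 87.4, 2.0; 8.00: 78.6, 2.8; 10.0: 72.6, 4.2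
- midnight (time / h: solid substrate / %, first product / %): 0.833: 98.9, 2.3; 1.50: 98.0, 0; 3.00: 95.7, 2.6; 5.00: 93.4, 0.1; 10.0: 88.5, 2.0

(each reading ± 1 percentage point)

- solid substrate is a solid; its amount is given per volume of the solution
- at the start none of the solid substrate is in solution

* how much solid substrate there is at 10 h, in percent of the solid substrate charged (only what is still solid)
* how much first product there is at 10 h, in percent of the solid substrate charged
* how much bis adduct there is at 10 h, in percent of the solid substrate charged
* how much triple product there is at 10 h, in percent of the solid substrate charged

The first speaker multiplied the fraction of solid gone by the charge and divided by the time. Midnight then gave 0.00943 M/h, the solid's draw-down rate: the amount of solid lost per hour, averaged up to the last reading. Autumn gave 0.0100 M/h and winter 0.0112 M/h.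

A second speaker pointed out that midnight held twice the solid of autumn, yet its rate read lower, so the loss looks zero order in solid, though midnight also held less reagent. A third asked about reagent. On the same 0.41 M of solid, winter held 1.58 times the reagent of autumn and lost solid 1.12 times as fast, which the meeting called a weak dependence.

Since the flask's reagent, 0.410 M, equals midnight's 0.41 M, the meeting carried midnight's rate over and reckoned 77.0% solid left at 10 h. The readings show solid and first product, so the split of the rest stayed open.

The forecast gives 77% solid, 2.8% first product, 14% bis adduct and 3% triple product, expecting “mostly bis adduct, with little triple product”.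

The flask gives 77.4% solid, 3.55% first product, 0.996% bis adduct and 0.684% triple product.

    starting material + first product → side product (k = 0.00130 /M/s)
    reagent + first product → bis adduct (k = 6.00 × 10⁻⁵ /M/s)
    solid substrate ⇌ starting material, rate k3*(cs3 - [starting material]) while solid is left; crystals form when [starting material] > cs3 (solubility = 0.0780 M, k = 5.60 × 10⁻⁵ /s)
    starting material + reagent → first product (k = 8.10 × 10⁻⁵ /M/s)
    reagent + bis adduct ⇌ triple product (K = 4.60 /M, k = 1.90 × 10⁻⁴ /M/s)

At 10.0 h the flask makes starting material 1.02 times as fast as it uses it up, a near steady state, and uses it 1.6 times as fast with reagent as with first product. Side product stands at 7.24%, each counted as two, above the bis adduct. For the neighbour read at 6.0 h, the draw-down rate gives 86.2% solid left; the computed neighbour holds 84.8%.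

Readings and results are simulated with made-up constants; the scatter is artificial.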